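**Plan**

1. Numbering used throughout: decalin C1–C10 with C10 = ring-fusion CH, C5 = ring-fusion C(Me), C9 = C(Me)(CH2Ar), C8 = CH(Me), C4 = CH(side chain), C3 = C(=CMe2); C11 = ArCH2; Ar = 2,5-dimethoxy-3-methylphenyl; β = face of H-10, α = face of 5-Me and 9-Me.
2. Retrosynthesis: quinone ⇐ dimethoxyarene; C3=CMe2 ⇐ C3 ketone; propanoate arm ⇐ acrylate on a C4 β-keto ester; ring A is then cut at C1–C10 and C3–C4, leaving a ring-B ketone with a C4 acetate arm on C5 and a three-carbon acryloylsilane (C1–C2–C3).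
3. Enabling feature: the C10 carbonyl of ring B lies between the quaternary carbons C5 and C9, so it cannot enolize, and it sits 1,3 to the enolizable C4 on the C5 arm; this nucleophile/electrophile pair takes up C3–C2–C1 in one anionic relay.
4. Forward: ring B from (5S)-5-methylcyclohexenone (two α′-alkylations for C9, Pd-catalysed allylation for C5), then ring A by the [3+3] annulation, then deoxygenation at C10, olefination at C3 and oxidation to the quinone.
5. Stereochemistry: C8 from the chiral pool; C9 by substrate control (anti to 8-Me) before C5 exists; C5 by the chiral Pd catalyst; C10 by hydrogen-atom delivery opposite the axial 5- and 9-methyls; C4 by equilibration next to the C3 ketone.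

Key step: step 11

Assumption: (5S)-5-methylcyclohex-2-en-1-one, 2,5-dimethoxy-3-methylbenzaldehyde and 1-methoxypropa-1,2-diene are treated as purchasable building blocks.

**Route**

Step 1
Reactants: 1 2,5-dimethoxy-3-methylbenzaldehyde
Product: 2 (2,5-dimethoxy-3-methylphenyl)methanol
Conditions: NaBH4, MeOH, 0 °C
Reagents that add atoms: none
Why: Hydride reduction of an aromatic aldehyde to the benzylic alcohol; no stereocentre is formed.

Step 2
Reactants: 2 (2,5-dimethoxy-3-methylphenyl)methanol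
Product: 3 1-(bromomethyl)-2,5-dimethoxy-3-methylbenzene
Conditions: PBr3, Et2O, 0 °C
Reagents that add atoms: phosphorus tribromide, BrP(Br)Br
Why: Substitution of an electron-rich benzylic alcohol by bromide through its phosphite ester.

Step 3
Reactants: 4 (5S)-5-methylcyclohex-2-en-1-one; 3 1-(bromomethyl)-2,5-dimethoxy-3-methylbenzene
Product: 5 (5S,6R)-6-[(2,5-dimethoxy-3-methylphenyl)methyl]-5-methylcyclohex-2-en-1-one
Conditions: LiN(i-Pr)2, THF, −78 °C; then 3, DMPU, −78 to −20 °C
Reagents that add atoms: none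
Why: Kinetic α′-enolate alkylation of a cyclohexenone, in which the benzylic bromide should enter anti to the adjacent 5-methyl (trans product); this centre is re-formed in step 4.

Step 4
Reactants: 5 (5S,6R)-6-[(2,5-dimethoxy-3-methylphenyl)methyl]-5-methylcyclohex-2-en-1-one
Product: 6 (5S,6S)-6-[(2,5-dimethoxy-3-methylphenyl)methyl]-5,6-dimethylcyclohex-2-en-1-one
Conditions: LiN(i-Pr)2, THF–DMPU, −78 °C; MeI, −78 to 0 °C
Reagents that add atoms: iodomethane, CI
Why: Second α′-enolate alkylation, in which MeI should approach anti to the neighbouring 8-methyl, so the quaternary C9 carries Me trans and CH2Ar cis to 8-Me as in the target (sequential α′-dialkylation of a 5-substituted cyclohexenone).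

Step 5
Reactants: 6 (5S,6S)-6-[(2,5-dimethoxy-3-methylphenyl)methyl]-5,6-dimethylcyclohex-2-en-1-one
Product: 8 (2S,3S)-2-[(2,5-dimethoxy-3-methylphenyl)methyl]-2,3,6-trimethylcyclohexan-1-one (both C6 epimers), via lithium enolate 7 (not isolated)
Conditions: LiBH(s-Bu)3, THF, −78 °C; then MeI, −78 to 0 °C
Reagents that add atoms: iodomethane, CI
Why: Conjugate (1,4) hydride reduction of the β-unsubstituted enone gives the regiodefined enolate, which is methylated at C5 (reductive alkylation); the C5 configuration is immaterial because C5 becomes an enol carbon in step 6.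

Step 6
Reactants: 8 (2S,3S)-2-[(2,5-dimethoxy-3-methylphenyl)methyl]-2,3,6-trimethylcyclohexan-1-one
Product: 9 (5S,6S)-6-[(2,5-dimethoxy-3-methylphenyl)methyl]-2,5,6-trimethylcyclohex-1-en-1-yl prop-2-en-1-yl carbonate
Conditions: KN(SiMe3)2, THF, −78 °C; ClCO2CH2CH=CH2, −78 to 0 °C
Reagents that add atoms: prop-2-en-1-yl carbonochloridate, C=CCOC(=O)Cl
Why: Only C5 carries an α-hydrogen (C9 is quaternary), so enolization is regiospecific and the hindered potassium enolate should be O-acylated by the chloroformate (enol carbonate formation).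

Step 7
Reactants: 9 (5S,6S)-6-[(2,5-dimethoxy-3-methylphenyl)methyl]-2,5,6-trimethylcyclohex-1-en-1-yl prop-2-en-1-yl carbonate
Product: 10 (2S,3S,6S)-2-[(2,5-dimethoxy-3-methylphenyl)methyl]-2,3,6-trimethyl-6-(prop-2-en-1-yl)cyclohexan-1-one
Conditions: Pd2(dba)3 (2.5 mol %), (S)-t-BuPHOX (6 mol %), THF, 25 °C
Reagents that add atoms: none
Why: Decarboxylative asymmetric allylic alkylation (Tsuji–Trost type): ionization and loss of CO2 give a palladium enolate/π-allyl pair that recombines inside the chiral ligand sphere, so the quaternary C5 (5-Me α, allyl β) is set by the catalyst, as for enol carbonates of 2,2,6-trisubstituted cyclohexanones.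

Step 8
Reactants: 10 (2S,3S,6S)-2-[(2,5-dimethoxy-3-methylphenyl)methyl]-2,3,6-trimethyl-6-(prop-2-en-1-yl)cyclohexan-1-one
Product: 12 2-[(1S,3S,4S)-3-[(2,5-dimethoxy-3-methylphenyl)methyl]-1,3,4-trimethyl-2-oxocyclohexyl]acetic acid, via keto aldehyde 11 (not isolated)
Conditions: OsO4 (2 mol %), NaIO4, 2,6-lutidine, dioxane–H2O, 25 °C; then NaClO2, NaH2PO4, 2-methylbut-2-ene, t-BuOH–H2O, 0 °C
Reagents that add atoms: sodium periodate, [Na+].[O-]I(=O)(=O)=O; sodium chlorite, [Na+].[O-]Cl=O
Why: Lemieux–Johnson cleavage of the terminal alkene followed by Pinnick oxidation turns the allyl group into the acetic acid arm (C4) without touching the electron-rich arene or the stereocentres.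

Step 9
Reactants: 12 2-[(1S,3S,4S)-3-[(2,5-dimethoxy-3-methylphenyl)methyl]-1,3,4-trimethyl-2-oxocyclohexyl]acetic acid
Product: 13 tert-butyl 2-[(1S,3S,4S)-3-[(2,5-dimethoxy-3-methylphenyl)methyl]-1,3,4-trimethyl-2-oxocyclohexyl]acetate
Conditions: Cl3CC(=NH)Ot-Bu, BF3·OEt2 (cat.), CH2Cl2–cyclohexane, 25 °C
Reagents that add atoms: tert-butyl 2,2,2-trichloroacetimidate, CC(C)(C)OC(=N)C(Cl)(Cl)Cl
Why: Acid-catalysed tert-butylation of the carboxylic acid by the trichloroacetimidate gives an ester that resists nucleophilic attack in step 11 and can be removed thermally in step 13.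

Step 10
Reactants: 14 1-methoxypropa-1,2-diene
Product: 16 1-[tert-butyl(dimethyl)silyl]prop-2-en-1-one, via silylated methoxyallene 15 (not isolated)
Conditions: n-BuLi, THF, −78 °C; t-BuMe2SiCl; then 1 M HCl, THF, 0 °C
Reagents that add atoms: tert-butyl(chloro)dimethylsilane, CC(C)(C)[Si](C)(C)Cl; water, O
Why: Lithiation of the allenyl ether at C1, C-silylation, and hydrolysis of the resulting enol ether is the standard entry to α,β-unsaturated acylsilanes.

Step 11
Reactants: 13 tert-butyl 2-[(1S,3S,4S)-3-[(2,5-dimethoxy-3-methylphenyl)methyl]-1,3,4-trimethyl-2-oxocyclohexyl]acetate; 16 1-[tert-butyl(dimethyl)silyl]prop-2-en-1-one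
Product: 20 tert-butyl 10-hydroxy-3-oxo-5α,8β,9α-trimethyl-9β-(ArCH2)decalin-4-carboxylate (C4 and C10 epimers), via lithium alkoxide 17 (not isolated), via siloxyallyl anion 18 (not isolated), via silyl enol ether 19 (not isolated)
Conditions: LiN(i-Pr)2, THF, −78 °C; 16, −78 °C, then −78 to −30 °C; AcOH, −78 °C; then Bu4NF, AcOH, THF, 0 °C
Reagents that add atoms: none
Why: Proposed new method: the ester enolate of 13 (C4) adds 1,2 to the acylsilane carbonyl (C3–C4), the α-silyl alkoxide 17 undergoes a 1,2-Brook rearrangement to the delocalized siloxyallyl anion 18, and its γ-carbon (C1) adds to the C10 ketone held 1,3 to C4 (C1–C10), so ring A closes in one anionic relay. The closest known reaction type is the Brook-rearrangement-mediated [3+2] annulation of acryloylsilanes with ketone enolates, in which the same allyl anion attacks the enolate's own carbonyl; here that carbonyl is a tert-butyl ester and the only ketone is three atoms away, which turns the [3+2] into a [3+3]. Ring A closes by 6-exo-trig addition to the C=O group through the γ-terminus, the α-terminus being excluded because it would give a four-membered ring. The new centres C10 (carbinol) and C4 need no control, because C10 is made trigonal in step 14 and reset in step 15 and C4 is set under thermodynamic control in step 15. The step needs 1,2- over 1,4-addition to 16 (hard lithium enolate at −78 °C), the ketone rather than the ester as internal electrophile (tert-butyl ester; the ketone between two quaternary carbons forms no competing enolate), and cyclization faster than proton transfer from C4–H (low temperature, allyl-type nucleophile suited to hindered ketones). Buffered fluoride then unmasks the C3 ketone from silyl enol ether 19.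

Step 12
Reactants: 20 tert-butyl 10-hydroxy-3-oxo-5α,8β,9α-trimethyl-9β-(ArCH2)decalin-4-carboxylate
Product: 21 tert-butyl 10-hydroxy-4-(3-methoxy-3-oxopropyl)-3-oxo-5α,8β,9α-trimethyl-9β-(ArCH2)decalin-4-carboxylate (epimers at C4 and C10)
Conditions: methyl acrylate, Cs2CO3 (20 mol %), MeCN, 25 °C
Reagents that add atoms: methyl prop-2-enoate, C=CC(=O)OC
Why: Base-catalysed Michael addition of the β-keto ester carbon C4 to methyl acrylate installs the complete propanoate arm regiospecifically; the configuration of the temporary quaternary C4 is irrelevant because the tert-butyl ester is removed in step 13.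

Step 13
Reactants: 21 tert-butyl 10-hydroxy-4-(3-methoxy-3-oxopropyl)-3-oxo-5α,8β,9α-trimethyl-9β-(ArCH2)decalin-4-carboxylate
Product: 22 methyl 3-[10-hydroxy-3-oxo-5α,8β,9α-trimethyl-9β-(ArCH2)decalin-4-yl]propanoate (epimers at C4 and C10)
Conditions: PhMe, 170 °C (sealed tube)
Reagents that add atoms: none
Why: Thermal retro-ene loss of isobutene from the tert-butyl β-keto ester and decarboxylation of the β-keto acid proceed under neutral conditions, leave the tertiary C10 alcohol and the methyl ester alone, and give C4–H next to the C3 ketone (epimers, equilibrated in step 15).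

Step 14
Reactants: 22 methyl 3-[10-hydroxy-3-oxo-5α,8β,9α-trimethyl-9β-(ArCH2)decalin-4-yl]propanoate
Product: 23 methyl 3-[3-oxo-5α,8β,9α-trimethyl-9β-(ArCH2)-Δ1(10)-octalin-4-yl]propanoate (C4 epimers)
Conditions: Ph2S[OC(CF3)2Ph]2, CH2Cl2, 0 to 25 °C
Reagents that add atoms: none
Why: Dialkoxysulfurane dehydration of the tertiary alcohol; C5 and C9 are quaternary, so only a C1 hydrogen can be lost and the C1=C10 alkene should form without acid, which avoids cation chemistry next to the electron-rich arene.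

Step 15
Reactants: 23 methyl 3-[3-oxo-5α,8β,9α-trimethyl-9β-(ArCH2)-Δ1(10)-octalin-4-yl]propanoate
Product: 24 methyl 3-[3-oxo-5α,8β,9α-trimethyl-9β-(ArCH2)-10β-H-decalin-4α-yl]propanoate (trans-decalin)
Conditions: Mn(dpm)3 (dpm = 2,2,6,6-tetramethylheptane-3,5-dionate, 10 mol %), PhSiH3, t-BuOOH, i-PrOH, 25 °C; then NaOMe (0.1 equiv), MeOH, 25 °C
Reagents that add atoms: none
Why: Mukaiyama-type hydrogen-atom-transfer hydrogenation puts H on C1 and the tertiary C10 radical should take its hydrogen on the β-face opposite the axial 5- and 9-methyls to give the trans-decalin; methoxide then equilibrates C4 to the equatorial arm (α, cis to 5-Me), the stable epimer of a 4-alkyl-5-methyl-3-ketone.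

Step 16
Reactants: 24 methyl 3-[3-oxo-5α,8β,9α-trimethyl-9β-(ArCH2)-10β-H-decalin-4α-yl]propanoate
Product: 26 methyl 3-[5α,8β,9α-trimethyl-9β-(ArCH2)-10β-H-3-(propan-2-ylidene)decalin-4α-yl]propanoate, via spiro β-lactone 25 (not isolated)
Conditions: LiN(i-Pr)2, PhOC(=O)CHMe2, THF, −78 °C; then 24, −78 to 0 °C; then DMF, 150 °C
Reagents that add atoms: phenyl 2-methylpropanoate, CC(C)C(=O)Oc1ccccc1
Why: β-Lactone olefination: aldol addition of the phenyl ester enolate to the C3 ketone, lactonization with loss of phenoxide, and thermal [2+2] cycloreversion with loss of CO2 should give the tetrasubstituted isopropylidene regiospecifically, with no acid and no change at C4.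

Step 17
Reactants: 26 methyl 3-[5α,8β,9α-trimethyl-9β-(ArCH2)-10β-H-3-(propan-2-ylidene)decalin-4α-yl]propanoate
Product: 27 3-[5α,8β,9α-trimethyl-9β-(ArCH2)-10β-H-3-(propan-2-ylidene)decalin-4α-yl]propanoic acid
Conditions: LiOH, THF–MeOH–H2O, 25 °C; then 1 M HCl
Reagents that add atoms: lithium hydroxide, [Li+].[OH-]
Why: Saponification of the unhindered methyl ester; C4 is no longer next to a carbonyl and cannot epimerize.

Step 18
Reactants: 27 3-[5α,8β,9α-trimethyl-9β-(ArCH2)-10β-H-3-(propan-2-ylidene)decalin-4α-yl]propanoic acid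
Product: 28 CNP0271365.1, 3-[5α,8β,9α-trimethyl-9β-[(5-methyl-3,6-dioxocyclohexa-1,4-dien-1-yl)methyl]-10β-H-3-(propan-2-ylidene)decalin-4α-yl]propanoic acid
Conditions: (NH4)2Ce(NO3)6, MeCN–H2O, 0 °C
Reagents that add atoms: water, O
Why: Oxidative demethylation of the 1,4-dimethoxyarene by the cerium oxidant (arene radical cation, attack of water, loss of methanol) gives the para-quinone; the hindered tetrasubstituted alkene and the acid should survive at 0 °C.

**Compound list**

1 | 2,5-dimethoxy-3-methylbenzaldehyde | COc1cc(C)c(OC)c(C=O)c1 | starting material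
2 | (2,5-dimethoxy-3-methylphenyl)methanol | COc1cc(C)c(OC)c(CO)c1 | intermediate
3 | 1-(bromomethyl)-2,5-dimethoxy-3-methylbenzene | COc1cc(C)c(OC)c(CBr)c1 | intermediate
4 | (5S)-5-methylcyclohex-2-en-1-one | O=C1C=CC[C@H](C)C1 | starting material
5 | (5S,6R)-6-[(2,5-dimethoxy-3-methylphenyl)methyl]-5-methylcyclohex-2-en-1-one | COc1cc(C)c(OC)c(C[C@H]2C(=O)C=CC[C@@H]2C)c1 | intermediate
6 | (5S,6S)-6-[(2,5-dimethoxy-3-methylphenyl)methyl]-5,6-dimethylcyclohex-2-en-1-one | COc1cc(C)c(OC)c(C[C@]2(C)C(=O)C=CC[C@@H]2C)c1 | intermediate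
7 | lithium (5S,6S)-6-[(2,5-dimethoxy-3-methylphenyl)methyl]-5,6-dimethylcyclohex-1-en-1-olate | [Li+].COc1cc(C)c(OC)c(C[C@]2(C)C([O-])=CCC[C@@H]2C)c1 | intermediate (not isolated)
8 | (2S,3S)-2-[(2,5-dimethoxy-3-methylphenyl)methyl]-2,3,6-trimethylcyclohexan-1-one (C6 epimers) | COc1cc(C)c(OC)c(C[C@]2(C)C(=O)C(C)CC[C@@H]2C)c1 | intermediate
9 | (5S,6S)-6-[(2,5-dimethoxy-3-methylphenyl)methyl]-2,5,6-trimethylcyclohex-1-en-1-yl prop-2-en-1-yl carbonate | COc1cc(C)c(OC)c(C[C@]2(C)C(OC(=O)OCC=C)=C(C)CC[C@@H]2C)c1 | intermediate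
10 | (2S,3S,6S)-2-[(2,5-dimethoxy-3-methylphenyl)methyl]-2,3,6-trimethyl-6-(prop-2-en-1-yl)cyclohexan-1-one | COc1cc(C)c(OC)c(C[C@]2(C)C(=O)[C@](C)(CC=C)CC[C@@H]2C)c1 | intermediate
11 | 2-[(1S,3S,4S)-3-[(2,5-dimethoxy-3-methylphenyl)methyl]-1,3,4-trimethyl-2-oxocyclohexyl]acetaldehyde | COc1cc(C)c(OC)c(C[C@]2(C)C(=O)[C@](C)(CC=O)CC[C@@H]2C)c1 | intermediate (not isolated)
12 | 2-[(1S,3S,4S)-3-[(2,5-dimethoxy-3-methylphenyl)methyl]-1,3,4-trimethyl-2-oxocyclohexyl]acetic acid | COc1cc(C)c(OC)c(C[C@]2(C)C(=O)[C@](C)(CC(=O)O)CC[C@@H]2C)c1 | intermediate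
13 | tert-butyl 2-[(1S,3S,4S)-3-[(2,5-dimethoxy-3-methylphenyl)methyl]-1,3,4-trimethyl-2-oxocyclohexyl]acetate | COc1cc(C)c(OC)c(C[C@]2(C)C(=O)[C@](C)(CC(=O)OC(C)(C)C)CC[C@@H]2C)c1 | intermediate
14 | 1-methoxypropa-1,2-diene | COC=C=C | starting material
15 | tert-butyl(1-methoxypropa-1,2-dien-1-yl)dimethylsilane | COC(=C=C)[Si](C)(C)C(C)(C)C | intermediate (not isolated)
16 | 1-[tert-butyl(dimethyl)silyl]prop-2-en-1-one | C=CC(=O)[Si](C)(C)C(C)(C)C | intermediate
17 | lithium alkoxide from 1,2-addition of the C4 ester enolate to 16 (C3 bears O–, silyl and vinyl) | [Li+].COc1cc(C)c(OC)c(C[C@]2(C)C(=O)[C@](C)(C(C(=O)OC(C)(C)C)C([O-])(C=C)[Si](C)(C)C(C)(C)C)CC[C@@H]2C)c1 | intermediate (not isolated)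
18 | lithium 2-silyloxyallyl anion (C3–C2–C1) after Brook rearrangement | [Li+].COc1cc(C)c(OC)c(C[C@]2(C)C(=O)[C@](C)(C(C(=O)OC(C)(C)C)C(O[Si](C)(C)C(C)(C)C)=C[CH2-])CC[C@@H]2C)c1 | intermediate (not isolated)
19 | tert-butyl 3-[tert-butyl(dimethyl)silyloxy]-10-hydroxy-5α,8β,9α-trimethyl-9β-(ArCH2)decal-2-ene-4-carboxylate (C4, C10 epimers) | COc1cc(C)c(OC)c(C[C@]2(C)C3(O)CC=C(O[Si](C)(C)C(C)(C)C)C(C(=O)OC(C)(C)C)[C@]3(C)CC[C@@H]2C)c1 | intermediate (not isolated)
20 | tert-butyl 10-hydroxy-3-oxo-5α,8β,9α-trimethyl-9β-(ArCH2)decalin-4-carboxylate (C4, C10 epimers) | COc1cc(C)c(OC)c(C[C@]2(C)C3(O)CCC(=O)C(C(=O)OC(C)(C)C)[C@]3(C)CC[C@@H]2C)c1 | intermediate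
21 | tert-butyl 10-hydroxy-4-(3-methoxy-3-oxopropyl)-3-oxo-5α,8β,9α-trimethyl-9β-(ArCH2)decalin-4-carboxylate (C4, C10 epimers) | COc1cc(C)c(OC)c(C[C@]2(C)C3(O)CCC(=O)C(CCC(=O)OC)(C(=O)OC(C)(C)C)[C@]3(C)CC[C@@H]2C)c1 | intermediate
22 | methyl 3-[10-hydroxy-3-oxo-5α,8β,9α-trimethyl-9β-(ArCH2)decalin-4-yl]propanoate (C4, C10 epimers) | COc1cc(C)c(OC)c(C[C@]2(C)C3(O)CCC(=O)C(CCC(=O)OC)[C@]3(C)CC[C@@H]2C)c1 | intermediate
23 | methyl 3-[3-oxo-5α,8β,9α-trimethyl-9β-(ArCH2)-Δ1(10)-octalin-4-yl]propanoate (C4 epimers) | COc1cc(C)c(OC)c(C[C@]2(C)C3=CCC(=O)C(CCC(=O)OC)[C@]3(C)CC[C@@H]2C)c1 | intermediate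
24 | methyl 3-[3-oxo-5α,8β,9α-trimethyl-9β-(ArCH2)-10β-H-decalin-4α-yl]propanoate | COc1cc(C)c(OC)c(C[C@]2(C)[C@H]3CCC(=O)[C@@H](CCC(=O)OC)[C@]3(C)CC[C@@H]2C)c1 | intermediate
25 | spiro β-lactone at C3 (3,3-dimethyloxetan-2-one spiro-fused to ring A) of 24 | COc1cc(C)c(OC)c(C[C@]2(C)[C@H]3CCC4(OC(=O)C4(C)C)[C@@H](CCC(=O)OC)[C@]3(C)CC[C@@H]2C)c1 | intermediate (not isolated)
26 | methyl 3-[5α,8β,9α-trimethyl-9β-(ArCH2)-10β-H-3-(propan-2-ylidene)decalin-4α-yl]propanoate | COc1cc(C)c(OC)c(C[C@]2(C)[C@H]3CCC(=C(C)C)[C@@H](CCC(=O)OC)[C@]3(C)CC[C@@H]2C)c1 | intermediate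
27 | 3-[5α,8β,9α-trimethyl-9β-(ArCH2)-10β-H-3-(propan-2-ylidene)decalin-4α-yl]propanoic acid | COc1cc(C)c(OC)c(C[C@]2(C)[C@H]3CCC(=C(C)C)[C@@H](CCC(=O)O)[C@]3(C)CC[C@@H]2C)c1 | intermediate
28 | CNP0271365.1 | CC1=CC(=O)C=C(C[C@]2(C)[C@H]3CCC(=C(C)C)[C@@H](CCC(=O)O)[C@]3(C)CC[C@@H]2C)C1=O | target

**Count and risks**

Total step count: 18. Longest linear sequence: 17 steps (steps 1–9 and 11–18; step 10 is a one-step side branch).

Step 11 (Proposed new method). The enolate may add to 16 in the conjugate sense. The siloxyallyl anion may be quenched by proton transfer from C4–H before it reaches the crowded C10 carbonyl. The ketone addition may also revert on warming (retro-allylation). The fallback sets out from 13 and uses two known reactions. A ketyl–olefin coupling of the C10 ketone with methyl acrylate (SmI2, t-BuOH, THF, −78 to 0 °C), followed by lactonization, should give the spiro-γ-lactone F1 and forms C1–C10. A Dieckmann-type acylation (KOt-Bu, THF, 0 °C), in which the tert-butyl ester enolate carbon C4 attacks the lactone carbonyl, then forms C3–C4. After acidification the route is rejoined at 20.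

Step 16. The ester enolate may deprotonate the hindered C3 ketone instead of adding to it, or the congested aldolate may revert before it lactonizes. The fallback sets out from 24. Dibromomethylenation of the ketone (CBr4, PPh3, PhMe, 110 °C; Ramirez-type olefination) should give the 1,1-dibromoalkene F2. Double methylation (Me2CuLi, Et2O, −20 to 0 °C, then MeI) replaces both bromines and rejoins the route at 26.

Step 7. Catalyst control at C5 may not override the facial bias of the chiral, α′-quaternary enolate, which would erode the diastereomer ratio. The fallback sets out from 6. Reductive allylation (LiBH(s-Bu)3, THF, −78 °C; then allyl bromide) should give the allyl ketone F3 as an epimer mixture. Its only α-hydrogen is removed (KN(SiMe3)2, THF, −78 °C) and the enolate is methylated with MeI under substrate control. After separation of the C5 epimers this rejoins the route at 10.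

**Further compounds**

F1 | step 11 | tert-butyl 2-[(1S,3S,4S)-3-[(2,5-dimethoxy-3-methylphenyl)methyl]-1,3,4-trimethylcyclohexyl]acetate carrying at C2 of the ring (C10) a spiro-fused 5-oxooxolane (γ-lactone, C10 epimers) | COc1cc(C)c(OC)c(C[C@]2(C)C3(CCC(=O)O3)[C@](C)(CC(=O)OC(C)(C)C)CC[C@@H]2C)c1
F2 | step 16 | methyl 3-[3-(dibromomethylidene)-5α,8β,9α-trimethyl-9β-(ArCH2)-10β-H-decalin-4α-yl]propanoate | COc1cc(C)c(OC)c(C[C@]2(C)[C@H]3CCC(=C(Br)Br)[C@@H](CCC(=O)OC)[C@]3(C)CC[C@@H]2C)c1
F3 | step 7 | (2S,3S)-2-[(2,5-dimethoxy-3-methylphenyl)methyl]-2,3-dimethyl-6-(prop-2-en-1-yl)cyclohexan-1-one (C6 epimers) | COc1cc(C)c(OC)c(C[C@]2(C)C(=O)C(CC=C)CC[C@@H]2C)c1
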